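**Strategy.** The six-membered ring is treated as a masked 2-methyl-5-substituted cyclohex-2-enone. The epoxide CH is a former ketone carbon, the methyl-bearing epoxide carbon and the adjacent CH–OAng a former enone C=C, and the ring CH2 the central carbon of a β-keto ester. One amine-catalysed Michael/aldol-condensation/decarboxylation between ethyl (E)-4-oxobut-2-enoate and tert-butyl 3-oxopentanoate therefore forms the CH2–CH(side chain) bond and the C(CH3)–CH(O) bond, closes the carbocycle and sets the side-chain-bearing stereocentre. The other four ring centres are relayed from it; the ester becomes the methylene-bearing side chain by Nozaki–Hiyama–Kishi coupling, and a late Shi epoxidation completes the target.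

Key step: step 1

Remark: the amine-catalysed conjugate addition and the acid-promoted ring closure/decarboxylation of step 1 are run in one flask without isolation and are counted as one operation.

Step 1
Reactants: 1 ethyl (2E)-4-oxobut-2-enoate; 2 tert-butyl 3-oxopentanoate
Product: 5 ethyl (1R)-4-methyl-5-oxocyclohex-3-ene-1-carboxylate, via Michael adduct 3 (not isolated), via tert-butyl ester 4 (not isolated)
Conditions: (S)-2-{bis[3,5-bis(trifluoromethyl)phenyl][(trimethylsilyl)oxy]methyl}pyrrolidine (10 mol%), PhCO2H (10 mol%), toluene, 0 °C to rt; then p-TsOH·H2O (20 mol%), 80 °C, same flask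
Reagents that add atoms: none
Why: The prolinol silyl ether condenses with 1 to an E-iminium ion, and the C2 carbon of 2 adds to its β-carbon (the carbon that bears the ester) in a Michael addition that forms the ring CH2–CH bond; the closest known reaction type is the amine-catalysed Michael/aldol-condensation route from β-keto esters and enals to 5-substituted cyclohex-2-enones, a formal [3+3] annulation of Robinson type. The new stereocentre is controlled by the catalyst, whose silyloxydiarylmethyl group shields one face of the iminium ion so that the nucleophile enters anti to it, which with the S catalyst should give the R centre of 5 and hence the ring CH configuration of the target. Acid then enolises the ethyl ketone of 3 towards its CH2 group and this carbon attacks the aldehyde in a 6-(enolendo)-exo-trig aldol closure, the only ring size open to the chain; loss of water gives the C(CH3)=CH bond of 4. The tert-butyl ester of 4 is cleaved by the same acid and the β-keto acid decarboxylates, so the configuration at the former C2 of 2 is irrelevant. The step needs site selectivity between the two alkene carbons of 1, secured by iminium activation, which makes the carbon β to the aldehyde the electrophile; it also needs the enantiomeric purity to survive the acid stage, which is expected because the new centre is α only to an ester and no retro-Michael path remains once the ring has formed.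

Step 2
Reactants: 5 ethyl (1R)-4-methyl-5-oxocyclohex-3-ene-1-carboxylate
Product: 6 ethyl (1S)-4-methyl-5-{[(trifluoromethyl)sulfonyl]oxy}cyclohexa-2,4-diene-1-carboxylate
Conditions: Tf2O, 2,6-di-tert-butyl-4-methylpyridine, CH2Cl2, 0 °C to rt
Reagents that add atoms: trifluoromethanesulfonic anhydride, O=S(=O)(OS(=O)(=O)C(F)(F)F)C(F)(F)F
Why: O-sulfonylation of the enone carbonyl gives a triflyloxy allyl cation that loses the γ-proton (thermodynamic enol triflate formation), which should give the linearly conjugated dienyl triflate; the existing stereocentre is not touched.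

Step 3
Reactants: 6 ethyl (1S)-4-methyl-5-{[(trifluoromethyl)sulfonyl]oxy}cyclohexa-2,4-diene-1-carboxylate
Product: 7 ethyl (1S,5S,6R)-5,6-dihydroxy-4-methyl-3-{[(trifluoromethyl)sulfonyl]oxy}cyclohex-3-ene-1-carboxylate
Conditions: OsO4 (2 mol%), N-methylmorpholine N-oxide, acetone–H2O, 0 °C
Reagents that add atoms: N-methylmorpholine N-oxide, C[N+]1([O-])CCOCC1; water, O (both hydroxyl oxygens are delivered through OsO4, O=[Os](=O)(=O)=O)
Why: Catalytic OsO4 syn-dihydroxylation should occur at the electron-richer disubstituted alkene (the triflyloxy-substituted one is deactivated) and from the face anti to the ester on the adjacent stereocentre, which sets both carbinol centres cis to each other and trans to the ester.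

Step 4
Reactants: 7 ethyl (1S,5S,6R)-5,6-dihydroxy-4-methyl-3-{[(trifluoromethyl)sulfonyl]oxy}cyclohex-3-ene-1-carboxylate
Product: 8 ethyl (1S,5S,6R)-5,6-dihydroxy-4-methylcyclohex-3-ene-1-carboxylate
Conditions: Pd(OAc)2 (5 mol%), PPh3, HCO2H, Bu3N, DMF, 60 °C
Reagents that add atoms: none
Why: Palladium-catalysed formate reduction of an alkenyl triflate (oxidative addition, formate exchange, decarboxylation, reductive elimination) replaces OTf by H without moving the alkene; no stereocentre is formed or touched.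

Step 5
Reactants: 8 ethyl (1S,5S,6R)-5,6-dihydroxy-4-methylcyclohex-3-ene-1-carboxylate
Product: 10 ethyl (1S,5S,6R)-5-hydroxy-6-[(4-methoxyphenyl)methoxy]-4-methylcyclohex-3-ene-1-carboxylate, via stannylene acetal 9 (not isolated)
Conditions: Bu2SnO, toluene, reflux with removal of water; then 4-methoxybenzyl chloride, Bu4NI, 90 °C
Reagents that add atoms: dibutyltin oxide, CCCC[Sn](=O)CCCC (retained only in 9); 4-methoxybenzyl chloride, COc1ccc(CCl)cc1
Why: Regioselective O-alkylation through a dibutylstannylene acetal, which activates the equatorial oxygen of a cis-1,2-diol, should place the PMB group on the hydroxyl next to the ester-bearing carbon and leave the pseudoaxial allylic hydroxyl free.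

Step 6
Reactants: 10 ethyl (1S,5S,6R)-5-hydroxy-6-[(4-methoxyphenyl)methoxy]-4-methylcyclohex-3-ene-1-carboxylate
Product: 12 1-{(1S,5S,6R)-5-hydroxy-6-[(4-methoxyphenyl)methoxy]-4-methylcyclohex-3-en-1-yl}ethan-1-one, via Weinreb amide 11 (not isolated)
Conditions: MeNHOMe·HCl, i-PrMgCl, THF, −20 °C; then MeMgBr, 0 °C
Reagents that add atoms: N,O-dimethylhydroxylamine hydrochloride, CNOC.Cl (retained only in 11); methylmagnesium bromide, C[Mg]Br
Why: Weinreb ketone synthesis in one flask, in which the magnesium amide converts the ester into the N-methoxy-N-methylamide and MeMgBr adds once through the chelated tetrahedral intermediate; the α-stereocentre already has the more stable equatorial arrangement trans to the neighbouring ether, so it should be retained.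

Step 7
Reactants: 12 1-{(1S,5S,6R)-5-hydroxy-6-[(4-methoxyphenyl)methoxy]-4-methylcyclohex-3-en-1-yl}ethan-1-one; 13 angelic acid [(2Z)-2-methylbut-2-enoic acid]
Product: 14 (1S,5S,6R)-5-acetyl-6-[(4-methoxyphenyl)methoxy]-2-methylcyclohex-2-en-1-yl (2Z)-2-methylbut-2-enoate
Conditions: 13, 2,4,6-trichlorobenzoyl chloride, Et3N, toluene, rt; then 12, toluene, 80 °C
Reagents that add atoms: none
Why: Yamaguchi-type esterification through the mixed 2,4,6-trichlorobenzoic anhydride acylates the hindered allylic alcohol with retention at carbon and, run without DMAP, should avoid Z to E isomerisation of the angelate.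

Step 8
Reactants: 14 (1S,5S,6R)-5-acetyl-6-[(4-methoxyphenyl)methoxy]-2-methylcyclohex-2-en-1-yl (2Z)-2-methylbut-2-enoate
Product: 15 (1R,2R,3R,4S,6R)-4-acetyl-3-[(4-methoxyphenyl)methoxy]-1-methyl-7-oxabicyclo[4.1.0]heptan-2-yl (2Z)-2-methylbut-2-enoate
Conditions: mCPBA, NaHCO3, CH2Cl2, 0 °C
Reagents that add atoms: 3-chloroperoxybenzoic acid, OOC(=O)c1cccc(Cl)c1
Why: Prilezhaev epoxidation of the only electron-rich alkene, in which the allylic angelate (held pseudoaxial by allylic strain with the vinylic methyl) blocks its own face, so the peracid should attack anti to both ring oxygens and set the two epoxide centres cis to the acetyl group; Baeyer–Villiger oxidation of the ketone is expected to be slower under buffered conditions.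

Step 9
Reactants: 15 (1R,2R,3R,4S,6R)-4-acetyl-3-[(4-methoxyphenyl)methoxy]-1-methyl-7-oxabicyclo[4.1.0]heptan-2-yl (2Z)-2-methylbut-2-enoate
Product: 17 (1R,2R,3R,4S,6R)-3-[(4-methoxyphenyl)methoxy]-1-methyl-4-(1-{[(trifluoromethyl)sulfonyl]oxy}ethenyl)-7-oxabicyclo[4.1.0]heptan-2-yl (2Z)-2-methylbut-2-enoate, via potassium enolate 16 (not isolated)
Conditions: KN(SiMe3)2, THF, −78 °C; then PhNTf2, −78 to 0 °C
Reagents that add atoms: potassium bis(trimethylsilyl)amide, C[Si](C)(C)[N-][Si](C)(C)C.[K+] (potassium retained only in 16); N-phenylbis(trifluoromethanesulfonimide), O=S(=O)(N(c1ccccc1)S(=O)(=O)C(F)(F)F)C(F)(F)F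
Why: Kinetic deprotonation of the methyl ketone at the methyl group by the bulky amide base, followed by O-triflation of the enolate, should give the 1,1-disubstituted enol triflate; no stereocentre is formed and the ring α-CH is not deprotonated.

Step 10
Reactants: 18 4-methylpent-3-en-1-ol
Product: 19 4-methylpent-3-enal
Conditions: Dess–Martin periodinane, NaHCO3, CH2Cl2, 0 °C; used as a crude solution
Reagents that add atoms: none
Why: Dess–Martin oxidation of a primary alcohol to the aldehyde under buffered, non-basic conditions, which should keep the β,γ-alkene out of conjugation.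

Step 11
Reactants: 17 enol triflate (see step 9); 19 4-methylpent-3-enal
Product: 20 (1R,2R,3R,4R,6R)-4-[(3S)-3-hydroxy-6-methylhepta-1,5-dien-2-yl]-3-[(4-methoxyphenyl)methoxy]-1-methyl-7-oxabicyclo[4.1.0]heptan-2-yl (2Z)-2-methylbut-2-enoate
Conditions: CrCl2 (4 equiv), valinol-derived oxazoline–sulfonamide ligand N-[2-(4-isopropyl-4,5-dihydrooxazol-2-yl)-6-methylphenyl]methanesulfonamide (4.4 equiv, antipode chosen for the 3S alcohol), Et3N, THF, rt; then NiCl2 (cat.), 17 and 19, rt
Reagents that add atoms: none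
Why: Nozaki–Hiyama–Kishi coupling, in which nickel inserts into the alkenyl triflate, transmetalation gives an alkenylchromium species and this adds to the aldehyde while esters, epoxide and ether are tolerated; the carbinol centre is set under catalyst control by the chiral chromium–sulfonamide complex.

Step 12
Reactants: 20 allylic alcohol (see step 11); 13 angelic acid
Product: 21 (1R,2R,3R,4R,6R)-3-[(4-methoxyphenyl)methoxy]-1-methyl-4-[(3S)-6-methyl-3-{[(2Z)-2-methylbut-2-enoyl]oxy}hepta-1,5-dien-2-yl]-7-oxabicyclo[4.1.0]heptan-2-yl (2Z)-2-methylbut-2-enoate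
Conditions: 13, 2,4,6-trichlorobenzoyl chloride, Et3N, toluene, rt; then 20, toluene, 80 °C
Reagents that add atoms: none
Why: Yamaguchi-type mixed-anhydride esterification of the secondary allylic alcohol with retention at carbon and without base-induced isomerisation of either angelate.

Step 13
Reactants: 21 bis-angelate (see step 12)
Product: 22 (1R,2R,3R,4R,6R)-4-[(3S)-4-[(2R)-3,3-dimethyloxiran-2-yl]-3-{[(2Z)-2-methylbut-2-enoyl]oxy}but-1-en-2-yl]-3-[(4-methoxyphenyl)methoxy]-1-methyl-7-oxabicyclo[4.1.0]heptan-2-yl (2Z)-2-methylbut-2-enoate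
Conditions: D-fructose-derived Shi ketone (30 mol%), KHSO5 (as 2KHSO5·KHSO4·K2SO4), K2CO3, Bu4NHSO4, MeCN–CH2(OMe)2–aqueous Na2B4O7 buffer, 0 °C
Reagents that add atoms: potassium peroxymonosulfate, [K+].[O-]S(=O)(=O)OO
Why: Shi epoxidation, in which the chiral dioxirane formed in situ epoxidises the electron-rich trisubstituted alkene through a spiro transition state; the D-fructose-derived ketone should give the R epoxide, and the 1,1-disubstituted and conjugated alkenes are too electron-poor to compete.

Step 14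
Reactants: 22 PMB ether (see step 13)
Product: 23 (1R,2R,3R,4R,6R)-4-[(3S)-4-[(2R)-3,3-dimethyloxiran-2-yl]-3-{[(2Z)-2-methylbut-2-enoyl]oxy}but-1-en-2-yl]-3-hydroxy-1-methyl-7-oxabicyclo[4.1.0]heptan-2-yl (2Z)-2-methylbut-2-enoate (target)
Conditions: DDQ, CH2Cl2–pH 7 phosphate buffer, 0 °C to rt
Reagents that add atoms: none
Why: Oxidative cleavage of the PMB ether by DDQ (hydride abstraction, then hydrolysis of the oxocarbenium ion) under buffered conditions should leave both epoxides and both angelates intact and avoid migration of the neighbouring acyl group.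

**Compound list**

1 | ethyl (2E)-4-oxobut-2-enoate | CCOC(=O)/C=C/C=O | starting material
2 | tert-butyl 3-oxopentanoate | CCC(=O)CC(=O)OC(C)(C)C | starting material
3 | 1-tert-butyl 4-ethyl (3R)-3-(2-oxoethyl)-2-propanoylbutanedioate (C2 epimers) | CCOC(=O)[C@H](CC=O)C(C(=O)CC)C(=O)OC(C)(C)C | intermediate (not isolated)
4 | 1-tert-butyl 2-ethyl (2R)-5-methyl-6-oxocyclohex-4-ene-1,2-dicarboxylate (C1 epimers) | CCOC(=O)[C@H]1C(C(=O)OC(C)(C)C)C(=O)C(C)=CC1 | intermediate (not isolated)
5 | ethyl (1R)-4-methyl-5-oxocyclohex-3-ene-1-carboxylate | CCOC(=O)[C@H]1CC(=O)C(C)=CC1 | intermediate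
6 | ethyl (1S)-4-methyl-5-{[(trifluoromethyl)sulfonyl]oxy}cyclohexa-2,4-diene-1-carboxylate | CCOC(=O)[C@H]1CC(OS(=O)(=O)C(F)(F)F)=C(C)C=C1 | intermediate
7 | ethyl (1S,5S,6R)-5,6-dihydroxy-4-methyl-3-{[(trifluoromethyl)sulfonyl]oxy}cyclohex-3-ene-1-carboxylate | CCOC(=O)[C@H]1CC(OS(=O)(=O)C(F)(F)F)=C(C)[C@H](O)[C@@H]1O | intermediate
8 | ethyl (1S,5S,6R)-5,6-dihydroxy-4-methylcyclohex-3-ene-1-carboxylate | CCOC(=O)[C@H]1CC=C(C)[C@H](O)[C@@H]1O | intermediate
9 | 2,2-dibutyl-1,3,2-dioxastannolane (stannylene acetal) of diol 8, cis-fused | CCOC(=O)[C@H]1CC=C(C)[C@@H]2O[Sn](CCCC)(CCCC)O[C@H]12 | intermediate (not isolated)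
10 | ethyl (1S,5S,6R)-5-hydroxy-6-[(4-methoxyphenyl)methoxy]-4-methylcyclohex-3-ene-1-carboxylate | CCOC(=O)[C@H]1CC=C(C)[C@H](O)[C@@H]1OCc1ccc(OC)cc1 | intermediate
11 | (1S,5S,6R)-5-hydroxy-N-methoxy-6-[(4-methoxyphenyl)methoxy]-N,4-dimethylcyclohex-3-ene-1-carboxamide | CON(C)C(=O)[C@H]1CC=C(C)[C@H](O)[C@@H]1OCc1ccc(OC)cc1 | intermediate (not isolated)
12 | 1-{(1S,5S,6R)-5-hydroxy-6-[(4-methoxyphenyl)methoxy]-4-methylcyclohex-3-en-1-yl}ethan-1-one | CC(=O)[C@H]1CC=C(C)[C@H](O)[C@@H]1OCc1ccc(OC)cc1 | intermediate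
13 | angelic acid, (2Z)-2-methylbut-2-enoic acid | O=C(O)/C(C)=C\C | starting material
14 | (1S,5S,6R)-5-acetyl-6-[(4-methoxyphenyl)methoxy]-2-methylcyclohex-2-en-1-yl (2Z)-2-methylbut-2-enoate | CC(=O)[C@H]1CC=C(C)[C@H](OC(=O)/C(C)=C\C)[C@@H]1OCc1ccc(OC)cc1 | intermediate
15 | (1R,2R,3R,4S,6R)-4-acetyl-3-[(4-methoxyphenyl)methoxy]-1-methyl-7-oxabicyclo[4.1.0]heptan-2-yl (2Z)-2-methylbut-2-enoate | CC(=O)[C@H]1C[C@H]2O[C@@]2(C)[C@H](OC(=O)/C(C)=C\C)[C@@H]1OCc1ccc(OC)cc1 | intermediate
16 | potassium enolate of 15 (methyl-side enolate) | C=C([O-])[C@H]1C[C@H]2O[C@@]2(C)[C@H](OC(=O)/C(C)=C\C)[C@@H]1OCc1ccc(OC)cc1.[K+] | intermediate (not isolated)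
17 | (1R,2R,3R,4S,6R)-3-[(4-methoxyphenyl)methoxy]-1-methyl-4-(1-{[(trifluoromethyl)sulfonyl]oxy}ethenyl)-7-oxabicyclo[4.1.0]heptan-2-yl (2Z)-2-methylbut-2-enoate | C=C(OS(=O)(=O)C(F)(F)F)[C@H]1C[C@H]2O[C@@]2(C)[C@H](OC(=O)/C(C)=C\C)[C@@H]1OCc1ccc(OC)cc1 | intermediate
18 | 4-methylpent-3-en-1-ol | CC(C)=CCCO | starting material
19 | 4-methylpent-3-enal | CC(C)=CCC=O | intermediate
20 | (1R,2R,3R,4R,6R)-4-[(3S)-3-hydroxy-6-methylhepta-1,5-dien-2-yl]-3-[(4-methoxyphenyl)methoxy]-1-methyl-7-oxabicyclo[4.1.0]heptan-2-yl (2Z)-2-methylbut-2-enoate | C=C([C@H](CC=C(C)C)O)[C@H]1C[C@H]2O[C@@]2(C)[C@H](OC(=O)/C(C)=C\C)[C@@H]1OCc1ccc(OC)cc1 | intermediate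
21 | (1R,2R,3R,4R,6R)-3-[(4-methoxyphenyl)methoxy]-1-methyl-4-[(3S)-6-methyl-3-{[(2Z)-2-methylbut-2-enoyl]oxy}hepta-1,5-dien-2-yl]-7-oxabicyclo[4.1.0]heptan-2-yl (2Z)-2-methylbut-2-enoate | C=C([C@H](CC=C(C)C)OC(=O)/C(C)=C\C)[C@H]1C[C@H]2O[C@@]2(C)[C@H](OC(=O)/C(C)=C\C)[C@@H]1OCc1ccc(OC)cc1 | intermediate
22 | (1R,2R,3R,4R,6R)-4-[(3S)-4-[(2R)-3,3-dimethyloxiran-2-yl]-3-{[(2Z)-2-methylbut-2-enoyl]oxy}but-1-en-2-yl]-3-[(4-methoxyphenyl)methoxy]-1-methyl-7-oxabicyclo[4.1.0]heptan-2-yl (2Z)-2-methylbut-2-enoate | C=C([C@H](C[C@H]1OC1(C)C)OC(=O)/C(C)=C\C)[C@H]1C[C@H]2O[C@@]2(C)[C@H](OC(=O)/C(C)=C\C)[C@@H]1OCc1ccc(OC)cc1 | intermediate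
23 | (1R,2R,3R,4R,6R)-4-[(3S)-4-[(2R)-3,3-dimethyloxiran-2-yl]-3-{[(2Z)-2-methylbut-2-enoyl]oxy}but-1-en-2-yl]-3-hydroxy-1-methyl-7-oxabicyclo[4.1.0]heptan-2-yl (2Z)-2-methylbut-2-enoate | C=C([C@H](C[C@H]1OC1(C)C)OC(=O)/C(C)=C\C)[C@H]1C[C@H]2O[C@@]2(C)[C@H](OC(=O)/C(C)=C\C)[C@@H]1O | target

**Step count.** Total: 14 steps. Longest linear sequence: 13 steps (steps 1–9 and 11–14); step 10 is the one-step side branch.

**Steps most likely to fail**

Step 11. The risk is poor facial selectivity in the addition of the alkenylchromium species to the aldehyde, because the ligand has to override a large chiral substrate; the side-chain carbinol would then form as a mixture of epimers. The fallback sets out from 17 and 19 and comes back at 20. The coupling is run with CrCl2 and catalytic NiCl2 in DMF without ligand and should give the allylic alcohol as both carbinol epimers F1. Dess–Martin oxidation should convert this into the α-methylene ketone F2. Corey–Bakshi–Shibata reduction with the (R)-methyl oxazaborolidine and catecholborane at −78 °C, in which the branched alkenyl group acts as the large substituent, should then return 20 with the S carbinol.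

Step 8. The risk is attack of the peracid on the wrong face of the ring alkene, with Baeyer–Villiger oxidation of the methyl ketone as a competing process. The fallback sets out from 14 and comes back at 15, and replaces steric control by hydroxyl delivery. NaBH4 in MeOH should reduce the methyl ketone to the 1-hydroxyethyl compound F3 (carbinol epimers, esters untouched). VO(acac)2 with t-BuOOH should then deliver the oxygen from the face of the bishomoallylic hydroxyl, which is the face of the side chain, to give the epoxy alcohol F4. Dess–Martin oxidation should return 15.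

Step 2. The risk is loss of the α′ proton in competition with the γ proton, which would give the cross-conjugated dienyl triflate and misdirect the dihydroxylation. The fallback sets out from 5 and comes back at 8, replacing steps 2 to 4. Isopropenyl acetate with p-TsOH at reflux should give the linearly conjugated dienol acetate F5 under thermodynamic control. Buffered mCPBA should attack its terminal alkene anti to the ester (vinylogous Rubottom-type oxidation) and give the γ-hydroxy enone F6. Hydroxyl-directed nucleophilic epoxidation (t-BuOOH, catalytic benzyltrimethylammonium hydroxide, THF, 0 °C) should give the epoxy ketone F7 with the epoxide cis to the hydroxyl. Wharton transposition (N2H4·H2O, AcOH, MeOH) should then give diol 8 directly.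

**Further compounds**

F1 | step 11 | (1R,2R,3R,4R,6R)-4-(3-hydroxy-6-methylhepta-1,5-dien-2-yl)-3-[(4-methoxyphenyl)methoxy]-1-methyl-7-oxabicyclo[4.1.0]heptan-2-yl (2Z)-2-methylbut-2-enoate, both carbinol epimers | C=C(C(O)CC=C(C)C)[C@H]1C[C@H]2O[C@@]2(C)[C@H](OC(=O)/C(C)=C\C)[C@@H]1OCc1ccc(OC)cc1
F2 | step 11 | (1R,2R,3R,4R,6R)-3-[(4-methoxyphenyl)methoxy]-1-methyl-4-(6-methyl-3-oxohepta-1,5-dien-2-yl)-7-oxabicyclo[4.1.0]heptan-2-yl (2Z)-2-methylbut-2-enoate | C=C(C(=O)CC=C(C)C)[C@H]1C[C@H]2O[C@@]2(C)[C@H](OC(=O)/C(C)=C\C)[C@@H]1OCc1ccc(OC)cc1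
F3 | step 8 | 5-(1-hydroxyethyl)-6-[(4-methoxyphenyl)methoxy]-2-methylcyclohex-2-en-1-yl (2Z)-2-methylbut-2-enoate, ring stereocentres as in 14, carbinol epimers | CC(O)[C@H]1CC=C(C)[C@H](OC(=O)/C(C)=C\C)[C@@H]1OCc1ccc(OC)cc1
F4 | step 8 | 4-(1-hydroxyethyl)-3-[(4-methoxyphenyl)methoxy]-1-methyl-7-oxabicyclo[4.1.0]heptan-2-yl (2Z)-2-methylbut-2-enoate, ring stereocentres as in 15, carbinol epimers | CC(O)[C@H]1C[C@H]2O[C@@]2(C)[C@H](OC(=O)/C(C)=C\C)[C@@H]1OCc1ccc(OC)cc1
F5 | step 2 | ethyl (1S)-5-(acetyloxy)-4-methylcyclohexa-2,4-diene-1-carboxylate | CCOC(=O)[C@H]1CC(OC(C)=O)=C(C)C=C1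
F6 | step 2 | ethyl (1S,2S)-2-hydroxy-4-methyl-5-oxocyclohex-3-ene-1-carboxylate | CCOC(=O)[C@H]1CC(=O)C(C)=C[C@@H]1O
F7 | step 2 | ethyl (1R,2R,3S,6R)-2-hydroxy-6-methyl-5-oxo-7-oxabicyclo[4.1.0]heptane-3-carboxylate | CCOC(=O)[C@H]1CC(=O)[C@]2(C)O[C@@H]2[C@@H]1O
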